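**Retrosynthetic overview**
- The target acid comes from chlorite oxidation of the corresponding depside aldehyde. The B-ring CHO serves as the latent CO2H, so no ester protecting group is needed.
- The depside aldehyde comes from O-methylation of the chelated 2'-OH. That phenol comes from 4-O-selective esterification of 2-heptyl-4,6-dimethoxybenzoic acid with 2-heptyl-4,6-dihydroxybenzaldehyde.
- Both halves come from one common aldehyde, 2-heptyl-4,6-dimethoxybenzaldehyde: oxidation gives the acid and BBr3 gives the diol. The aldehyde comes from Vilsmeier formylation of 1-heptyl-3,5-dimethoxybenzene.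
- Key C–C bond is aryl–C1 of the heptyl chain. 1-Bromo-3,5-dimethoxybenzene is joined to heptanal, whose carbonyl carbon acts as a carbanion equivalent through its NH2-hydrazone (Ni catalysis). Loss of N2 leaves the CH2 directly.
- No ring is formed. Both benzene rings come from the same purchased bromoarene.

Assumption: the SMILES holds no stereocentre and no stereogenic double bond, so the target is achiral and no stereocontrol is needed.

**Step 1**
Reactants: 1 1-bromo-3,5-dimethoxybenzene; 2 heptanal
Product: 4 1-heptyl-3,5-dimethoxybenzene, via heptanal hydrazone 3 (not isolated)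
Conditions: (i) 2, N2H4·H2O (1.1 equiv to 2), THF, rt, 1 h, then Na2SO4. (ii) Solution of 3 (2 equiv) added to 1, Ni(cod)2 (10 mol %), PMe3 (20 mol %), LiOt-Bu (2 equiv), THF, 60 °C, 16 h, Ar.
Reagents that add atoms: hydrazine (used as the monohydrate), NN (its two N atoms stand only in 3 and leave as N2)
Why: Proposed new method: Ni(0) inserts into the C–Br bond of 1, the deprotonated hydrazone 3 binds through N and shifts to C (1,2-diaza-allyl shift) so that the former aldehyde carbon sits on nickel as a carbanion equivalent, C(sp2)–C(sp3) reductive elimination gives the benzylic diazene ArCH(C6H13)N=NH, and base-induced loss of N2 (the last stage of a Wolff–Kishner reduction, eased by the benzylic position) leaves the CH2, so two carbons that are both electrophilic in 1 and 2 are joined with no later deoxygenation; the closest known reaction type is the nickel-catalysed cross-coupling of aryl aldehyde hydrazones with aryl halides (hydrazone umpolung), aliphatic aldehyde hydrazones are known carbanion equivalents in Ru-catalysed carbonyl additions, and the new element is an enolisable aliphatic hydrazone on nickel, where the small strongly donating phosphine should hold back β-hydride elimination.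

**Step 2**
Reactants: 4 1-heptyl-3,5-dimethoxybenzene
Product: 6 2-heptyl-4,6-dimethoxybenzaldehyde, via aryl iminium salt 5 (not isolated)
Conditions: POCl3 (1.5 equiv), DMF, 0 → 60 °C, 3 h; then ice–H2O.
Reagents that add atoms: N,N-dimethylformamide, CN(C)C=O; phosphoryl chloride, O=P(Cl)(Cl)Cl (counter-ion of 5 only); water, O
Why: Vilsmeier–Haack formylation, in which the bulky chloroiminium ion attacks the position para to one OMe and ortho to the other rather than the crowded site between the two OMe groups, as is the rule for 5-alkylresorcinol dimethyl ethers, and hydrolysis of 5 gives the aldehyde.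

**Step 3** (about half of 6)
Reactants: 6 2-heptyl-4,6-dimethoxybenzaldehyde
Product: 7 2-heptyl-4,6-dimethoxybenzoic acid
Conditions: NaClO2, NaH2PO4, 2-methyl-2-butene (10 equiv), t-BuOH–H2O, rt.
Reagents that add atoms: sodium chlorite, [Na+].[O-]Cl=O
Why: Pinnick (Lindgren) oxidation, in which chlorous acid adds to the hindered aldehyde and fragments to the acid while excess 2-methyl-2-butene traps HOCl before it can chlorinate the electron-rich ring.

**Step 4** (other half of 6)
Reactants: 6 2-heptyl-4,6-dimethoxybenzaldehyde
Product: 8 2-heptyl-4,6-dihydroxybenzaldehyde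
Conditions: BBr3 (4 equiv), CH2Cl2, −78 °C → rt, 12 h; then H2O, 0 °C.
Reagents that add atoms: none
Why: Lewis-acid aryl methyl ether cleavage, in which BBr3 removes the carbonyl-chelated ortho OMe first and, in excess at rt, the para OMe too, and any ArCHBr2 or boron adduct formed at the electron-rich aldehyde reverts to CHO on aqueous quench.

**Step 5**
Reactants: 7 2-heptyl-4,6-dimethoxybenzoic acid; 8 2-heptyl-4,6-dihydroxybenzaldehyde
Product: 10 4-formyl-3-heptyl-5-hydroxyphenyl 2-heptyl-4,6-dimethoxybenzoate, via mixed trifluoroacetic anhydride 9 (not isolated)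
Conditions: (CF3CO)2O (3 equiv), dry toluene, rt, 4–16 h (7:8 = 1:1).
Reagents that add atoms: trifluoroacetic anhydride, O=C(OC(=O)C(F)(F)F)C(F)(F)F (its CF3CO unit stands only in 9)
Why: Mixed-anhydride (TFAA) depside esterification, in which the hindered electron-rich acid ionises from 9 to an acylium-like species that acylates the free para OH, while the ortho OH is held in a strong hydrogen bond to the CHO and stays unreacted.

**Step 6**
Reactants: 10 4-formyl-3-heptyl-5-hydroxyphenyl 2-heptyl-4,6-dimethoxybenzoate
Product: 11 4-formyl-3-heptyl-5-methoxyphenyl 2-heptyl-4,6-dimethoxybenzoate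
Conditions: MeI (3 equiv), K2CO3 (1.5 equiv), dry DMF, rt.
Reagents that add atoms: iodomethane, CI
Why: Williamson O-methylation, in which the salicylaldehyde-type OH is the only acidic site left and the di-ortho-substituted electron-rich aroyl ester is too hindered to be attacked under anhydrous carbonate conditions.

**Step 7**
Reactants: 11 4-formyl-3-heptyl-5-methoxyphenyl 2-heptyl-4,6-dimethoxybenzoate
Product: 12 2-heptyl-4-[(2-heptyl-4,6-dimethoxybenzoyl)oxy]-6-methoxybenzoic acid (target)
Conditions: NaClO2, NaH2PO4, 2-methyl-2-butene (10 equiv), t-BuOH–THF–H2O, 0 °C → rt.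
Reagents that add atoms: sodium chlorite, [Na+].[O-]Cl=O
Why: Pinnick oxidation, in which mildly acidic chlorite turns CHO into CO2H without touching the aryl ester, the ethers or the chains, so the acid is unveiled with no deprotection and no stereocentre is involved.

**Compound list**
1 | 1-bromo-3,5-dimethoxybenzene | COc1cc(Br)cc(OC)c1 | starting material
2 | heptanal | CCCCCCC=O | starting material
3 | (E)-heptanal hydrazone (heptylidenehydrazine) | CCCCCC/C=N/N | intermediate
4 | 1-heptyl-3,5-dimethoxybenzene | CCCCCCCc1cc(OC)cc(OC)c1 | intermediate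
5 | [(2-heptyl-4,6-dimethoxyphenyl)methylidene]dimethylammonium dichlorophosphate | CCCCCCCc1cc(OC)cc(OC)c1C=[N+](C)C.[O-]P(=O)(Cl)Cl | intermediate
6 | 2-heptyl-4,6-dimethoxybenzaldehyde | CCCCCCCc1cc(OC)cc(OC)c1C=O | intermediate
7 | 2-heptyl-4,6-dimethoxybenzoic acid | CCCCCCCc1cc(OC)cc(OC)c1C(=O)O | intermediate
8 | 2-heptyl-4,6-dihydroxybenzaldehyde | CCCCCCCc1cc(O)cc(O)c1C=O | intermediate
9 | 2-heptyl-4,6-dimethoxybenzoic trifluoroacetic anhydride | CCCCCCCc1cc(OC)cc(OC)c1C(=O)OC(=O)C(F)(F)F | intermediate
10 | 4-formyl-3-heptyl-5-hydroxyphenyl 2-heptyl-4,6-dimethoxybenzoate | CCCCCCCc1cc(OC(=O)c2c(CCCCCCC)cc(OC)cc2OC)cc(O)c1C=O | intermediate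
11 | 4-formyl-3-heptyl-5-methoxyphenyl 2-heptyl-4,6-dimethoxybenzoate | CCCCCCCc1cc(OC(=O)c2c(CCCCCCC)cc(OC)cc2OC)cc(OC)c1C=O | intermediate
12 | 2-heptyl-4-[(2-heptyl-4,6-dimethoxybenzoyl)oxy]-6-methoxybenzoic acid | CCCCCCCc1cc(OC(=O)c2c(CCCCCCC)cc(OC)cc2OC)cc(OC)c1C(=O)O | target

**Total step count:** 7 (the one-pot hydrazone formation and coupling counts as one).
**Longest linear sequence:** 6 (steps 1, 2, 4, 5, 6, 7; step 3 is the one-step branch).

**Three steps most likely to fail**

**Step 1.** An aliphatic hydrazone on nickel may undergo N-arylation, β-hydride elimination, hydrodebromination of 1, or azine formation. The fallback sets out from 2, with 1 as partner, and comes back at 4. It keeps the same bond and the same reversed polarity of the aldehyde carbon but runs through a palladium carbene.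
- Compound 2 is condensed with tosylhydrazide (MeOH, rt) to heptanal N-tosylhydrazone F1.
- LiOt-Bu in dioxane at 100 °C releases 1-diazoheptane F2 in the flask.
- F2 is taken up by the ArPdBr complex made from 1 (Pd2(dba)3, XPhos). Carbene formation, aryl migration and β-hydride elimination give (E)-1-(hept-1-en-1-yl)-3,5-dimethoxybenzene F3.
- H2 over Pd/C in EtOAc saturates F3 to 4.
- The cost is two extra steps.

**Step 4.** The second demethylation may stall on the carbonyl-deactivated ring, or the aldehyde may be damaged by BBr3. The fallback sets out from 4 and comes back at 8. It reverses the order, so the ethers are cleaved before any carbonyl is present.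
- BBr3 in CH2Cl2 turns 4 into 5-heptylbenzene-1,3-diol F4.
- Vilsmeier formylation of the free resorcinol (POCl3, DMF, 0 °C → rt) passes through [(2-heptyl-4,6-dihydroxyphenyl)methylidene]dimethylammonium dichlorophosphate F5.
- Water hydrolyses F5 to 8. The regiochemistry is ortho/para to the two OH groups and next to the chain, as known for orcinol and olivetol.
- Compound 6 is then made only for step 3. The cost is one extra step.

**Step 6.** Phenoxide or carbonate may cleave or transacylate the activated aryl ester, or the chelated OH may methylate sluggishly. The fallback sets out from 8 and comes back at 11. The methyl group is placed before the ester bond exists.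
- The non-chelated para OH of 8 is alkylated selectively (allyl bromide 1.05 equiv, KHCO3, DMF, rt) to 4-(allyloxy)-2-heptyl-6-hydroxybenzaldehyde F6.
- MeI and K2CO3 in DMF give 4-(allyloxy)-2-heptyl-6-methoxybenzaldehyde F7.
- Pd(PPh3)4 with morpholine in THF removes the allyl group without touching the aldehyde and gives 2-heptyl-4-hydroxy-6-methoxybenzaldehyde F8.
- F8 has a single OH and is esterified with 7 through 9 (TFAA, toluene) straight to 11.
- The cost is two extra steps.

**Further compounds**
F1 | step 1 | heptanal N-tosylhydrazone | CCCCCC/C=N/NS(=O)(=O)c1ccc(C)cc1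
F2 | step 1 | 1-diazoheptane | CCCCCCC=[N+]=[N-]
F3 | step 1 | (E)-1-(hept-1-en-1-yl)-3,5-dimethoxybenzene | CCCCC/C=C/c1cc(OC)cc(OC)c1
F4 | step 4 | 5-heptylbenzene-1,3-diol | CCCCCCCc1cc(O)cc(O)c1
F5 | step 4 | [(2-heptyl-4,6-dihydroxyphenyl)methylidene]dimethylammonium dichlorophosphate | CCCCCCCc1cc(O)cc(O)c1C=[N+](C)C.[O-]P(=O)(Cl)Cl
F6 | step 6 | 4-(allyloxy)-2-heptyl-6-hydroxybenzaldehyde | C=CCOc1cc(O)c(C=O)c(CCCCCCC)c1
F7 | step 6 | 4-(allyloxy)-2-heptyl-6-methoxybenzaldehyde | C=CCOc1cc(OC)c(C=O)c(CCCCCCC)c1
F8 | step 6 | 2-heptyl-4-hydroxy-6-methoxybenzaldehyde | CCCCCCCc1cc(O)cc(OC)c1C=O
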